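## Retrosynthetic overview

1. Polymatin A ⇒ (C12 moved from O9 to O6, translactonisation) a bridged 6‑hydroxy‑9,12‑δ‑lactone ⇒ (C6–C7 bond) an open‑chain C6 enal whose C7 is the nucleophilic carbon of a 3‑(silylmethyl)‑5,6‑dihydropyran‑2‑one. This is a cation‑type C6–C7 closure of a farnesane‑like chain followed by O6 lactonisation on C12: ten‑membered carbocycle first, γ‑lactone second, as in germacranolide biosynthesis.
2. The dihydropyranone, a temporary ring that locks the allylsilane geometry and masks 9‑OH ⇒ ring‑closing metathesis of a C9 2‑(silylmethyl)acrylate with a C8 vinyl group.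
3. C8 angelate / C9 hydroxyl (threo) ⇒ SN2 opening of a cis‑vinyl epoxide by angelic acid ⇒ (Z)‑γ‑chloroallylboration of a 2‑formyl enoate.
4. The 2‑formyl enoate ⇒ Morita–Baylis–Hillman adduct of methyl acrylate with the C1–C6 aldehyde obtained by ozonolysis of geranyl acetate.

Assumption: the Ipc2B reagent derived from (−)‑α‑pinene adds to the Re face of the formyl enoate as it does with simple aldehydes; positions in all compounds use the germacrane numbering (C1–C15) of the target.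

## Route

Step 1
Reactants: 1 geranyl acetate, (2E)‑3,7‑dimethylocta‑2,6‑dien‑1‑yl acetate
Product: 2 (2E)‑3‑methyl‑6‑oxohex‑2‑en‑1‑yl acetate
Conditions: O3 (1.0 equiv, Sudan Red 7B end point), pyridine (3 equiv), CH2Cl2, −78 °C; Me2S, −78 °C to rt
Reagents that add atoms: ozone, O=[O+][O-]
Why: Ozonolysis, in which ozone attacks the electron‑rich 6,7‑alkene much faster than the 2,3‑alkene deactivated by the allylic acetate; no stereocentre is formed and the E alkene (later C4=C5) is untouched.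

Step 2
Reactants: 2 (2E)‑3‑methyl‑6‑oxohex‑2‑en‑1‑yl acetate; 3 methyl acrylate
Product: 4 methyl (6E)‑8‑acetoxy‑3‑hydroxy‑6‑methyl‑2‑methylideneoct‑6‑enoate (racemic)
Conditions: DABCO (0.5 equiv), 3 (5 equiv, neat), rt, 4 d
Reagents that add atoms: none
Why: Morita–Baylis–Hillman reaction of the unhindered aliphatic aldehyde, forming the C1–C10 bond; the racemic carbinol centre is removed in step 3.

Step 3
Reactants: 4 methyl (6E)‑8‑acetoxy‑3‑hydroxy‑6‑methyl‑2‑methylideneoct‑6‑enoate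
Product: 5 methyl (2Z,6E)‑8‑acetoxy‑2‑(bromomethyl)‑6‑methylocta‑2,6‑dienoate
Conditions: NBS (1.3 equiv), Me2S (1.5 equiv), CH2Cl2, 0 °C to rt
Reagents that add atoms: N‑bromosuccinimide, O=C1CCC(=O)N1Br
Why: Under Corey–Kim conditions bromide displaces the alkoxysulfonium group with allylic transposition (SN2′), giving the thermodynamically preferred Z bromide with C2 cis to CH2Br, which is the ring‑cis C1=C10 geometry of the target.

Step 4
Reactants: 5 methyl (2Z,6E)‑8‑acetoxy‑2‑(bromomethyl)‑6‑methylocta‑2,6‑dienoate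
Product: 6 methyl (2E,6E)‑8‑acetoxy‑2‑formyl‑6‑methylocta‑2,6‑dienoate
Conditions: NMO (2.5 equiv), 4 Å MS, MeCN, 0 °C to rt; short silica plug, used at once
Reagents that add atoms: N‑methylmorpholine N‑oxide, C[N+]1([O-])CCOCC1
Why: Ganem‑type N‑oxide oxidation (SN2 at C9, then loss of N‑methylmorpholine) gives the aldehyde with the alkene geometry retained (C2 cis to CHO), and immediate use limits E/Z equilibration.

Step 5
Reactants: 6 methyl (2E,6E)‑8‑acetoxy‑2‑formyl‑6‑methylocta‑2,6‑dienoate; 7 allyl chloride; 8 (+)‑B‑methoxydiisopinocampheylborane (Ipc groups from (−)‑α‑pinene)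
Product: 11 methyl (2E,6E)‑8‑acetoxy‑2‑[(1S,2S)‑2‑chloro‑1‑hydroxybut‑3‑en‑1‑yl]‑6‑methylocta‑2,6‑dienoate, via chloroallylborane 9 (not isolated), via borinate ester 10 (not isolated)
Conditions: 7 (1.6 equiv), 8 (1.3 equiv), lithium dicyclohexylamide (1.5 equiv), Et2O, −95 °C; BF3·OEt2 (2.5 equiv); 6, −95 °C, 4 h; 2‑aminoethanol, 0 °C
Reagents that add atoms: none
Why: Brown–Oehlschlager asymmetric γ‑chloroallylboration, in which the (Z)‑γ‑chloroallylborane reacts through a Zimmerman–Traxler chair (Z gives syn) and the Ipc groups direct attack to the Re face of the aldehyde, setting 9S and 8S.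

Step 6
Reactants: 11 methyl (2E,6E)‑8‑acetoxy‑2‑[(1S,2S)‑2‑chloro‑1‑hydroxybut‑3‑en‑1‑yl]‑6‑methylocta‑2,6‑dienoate
Product: 12 methyl (2E,6E)‑2‑[(2S,3R)‑3‑ethenyloxiran‑2‑yl]‑8‑hydroxy‑6‑methylocta‑2,6‑dienoate
Conditions: K2CO3 (2.2 equiv), MeOH, 0 °C, 2 h
Reagents that add atoms: none
Why: The C9 alkoxide displaces the allylic chloride (intramolecular Williamson SN2, inversion at C8) to give the cis‑epoxide (8R,9S), and the same medium removes the primary allylic acetate by methanolysis.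

Step 7
Reactants: 12 methyl (2E,6E)‑2‑[(2S,3R)‑3‑ethenyloxiran‑2‑yl]‑8‑hydroxy‑6‑methylocta‑2,6‑dienoate
Product: 13 methyl (2E,6E)‑2‑[(2S,3R)‑3‑ethenyloxiran‑2‑yl]‑6‑methyl‑8‑oxoocta‑2,6‑dienoate
Conditions: MnO2 (15 equiv), CH2Cl2, rt
Reagents that add atoms: none
Why: Allylic oxidation with MnO2 converts only the primary allylic alcohol into the E enal (C6) and leaves the epoxide and the enoate untouched.

Step 8
Reactants: 13 methyl (2E,6E)‑2‑[(2S,3R)‑3‑ethenyloxiran‑2‑yl]‑6‑methyl‑8‑oxoocta‑2,6‑dienoate; 14 angelic acid, (2Z)‑2‑methylbut‑2‑enoic acid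
Product: 15 methyl (2E,6E)‑2‑[(1S,2S)‑1‑hydroxy‑2‑{[(2Z)‑2‑methylbut‑2‑enoyl]oxy}but‑3‑en‑1‑yl]‑6‑methyl‑8‑oxoocta‑2,6‑dienoate
Conditions: 14 (3 equiv), Cs2CO3 (0.3 equiv), DMF, 45 °C
Reagents that add atoms: none
Why: Carboxylate SN2 opening of the vinyl epoxide at C8 (activated by the simple vinyl group and less hindered than C9, which sits next to the fully substituted enoate carbon) inverts C8 to 8S and puts the angelate directly on O8 with O9 free, while the excess acid buffers the alkoxide against acyl migration.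

Step 9
Reactants: 16 ethyl 2‑[(trimethylsilyl)methyl]prop‑2‑enoate
Product: 17 2‑[(trimethylsilyl)methyl]prop‑2‑enoic acid
Conditions: LiOH·H2O (1.5 equiv), THF/H2O 3:1, 0 °C to rt; 1 M HCl to pH 3
Reagents that add atoms: lithium hydroxide, [Li+].[OH-]
Why: Saponification of the ethyl ester followed by acidification gives the acid, the allylsilane being stable to cold aqueous base.

Step 10
Reactants: 15 methyl (2E,6E)‑2‑[(1S,2S)‑1‑hydroxy‑2‑{[(2Z)‑2‑methylbut‑2‑enoyl]oxy}but‑3‑en‑1‑yl]‑6‑methyl‑8‑oxoocta‑2,6‑dienoate; 17 2‑[(trimethylsilyl)methyl]prop‑2‑enoic acid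
Product: 18 methyl (2E,6E)‑6‑methyl‑2‑[(1S,2S)‑2‑{[(2Z)‑2‑methylbut‑2‑enoyl]oxy}‑1‑({2‑[(trimethylsilyl)methyl]prop‑2‑enoyl}oxy)but‑3‑en‑1‑yl]‑8‑oxoocta‑2,6‑dienoate
Conditions: DCC (1.5 equiv), DMAP (0.1 equiv), CH2Cl2, 0 °C to rt
Reagents that add atoms: none
Why: Steglich esterification acylates the only free hydroxyl (O9) under nearly neutral conditions, so the neighbouring angelate does not migrate and no stereocentre is touched.

Step 11
Reactants: 18 methyl (2E,6E)‑6‑methyl‑2‑[(1S,2S)‑2‑{[(2Z)‑2‑methylbut‑2‑enoyl]oxy}‑1‑({2‑[(trimethylsilyl)methyl]prop‑2‑enoyl}oxy)but‑3‑en‑1‑yl]‑8‑oxoocta‑2,6‑dienoate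
Product: 19 methyl (2E,6E)‑6‑methyl‑2‑[(2S,3S)‑3‑{[(2Z)‑2‑methylbut‑2‑enoyl]oxy}‑6‑oxo‑5‑[(trimethylsilyl)methyl]‑3,6‑dihydro‑2H‑pyran‑2‑yl]‑8‑oxoocta‑2,6‑dienoate
Conditions: second‑generation Grubbs catalyst, (H2IMes)(PCy3)Cl2Ru=CHPh (5 mol %), CH2Cl2 (5 mM), 40 °C
Reagents that add atoms: none
Why: Ring‑closing metathesis of the two terminal alkenes (the trisubstituted alkenes are inert) gives the six‑membered unsaturated lactone, which forms C7=C11, ties up O9 and fixes the allylsilane geometry for the ring closure.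

Step 12
Reactants: 19 methyl (2E,6E)‑6‑methyl‑2‑[(2S,3S)‑3‑{[(2Z)‑2‑methylbut‑2‑enoyl]oxy}‑6‑oxo‑5‑[(trimethylsilyl)methyl]‑3,6‑dihydro‑2H‑pyran‑2‑yl]‑8‑oxoocta‑2,6‑dienoate
Product: 22 polymatin A, via difluoroboryl alkoxide 20 (not isolated), via bridged hydroxy delta‑lactone 21 (not isolated)
Conditions: BF3·OEt2 (3 equiv), 2,6‑di‑tert‑butyl‑4‑methylpyridine (0.3 equiv), CH2Cl2 (1 mM, syringe‑pump addition of 19), −78 to −30 °C; aq NaHCO3; then PPTS (10 mol %), CH2Cl2, rt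
Reagents that add atoms: none
Why: Proposed new method: BF3 turns the C6 enal into an allyl‑cation equivalent that is attacked by C7 of the ring‑locked 2‑(silylmethyl)enoate, and loss of silicon creates the C11=C13 methylene without a C7 carbanion that could expel the C8 angelate (closest known: Hosomi–Sakurai additions of 2‑(trimethylsilylmethyl)acrylates to aldehydes and their intramolecular versions giving carbocycle‑fused α‑methylene lactones); C6 should add anti to the pseudoaxial C8 angelate (7S) in a synclinal arrangement with H6 in the crowded sector (6R), after which the 6‑hydroxyl opens the strained bridging δ‑lactone to the trans‑fused γ‑lactone and frees 9‑OH.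

## Compound list

1 | geranyl acetate, (2E)‑3,7‑dimethylocta‑2,6‑dien‑1‑yl acetate | CC(C)=CCC/C(C)=C/COC(C)=O | starting material
2 | (2E)‑3‑methyl‑6‑oxohex‑2‑en‑1‑yl acetate | O=CCC/C(C)=C/COC(C)=O | intermediate
3 | methyl acrylate | C=CC(=O)OC | starting material
4 | methyl (6E)‑8‑acetoxy‑3‑hydroxy‑6‑methyl‑2‑methylideneoct‑6‑enoate, racemic | C=C(C(=O)OC)C(O)CC/C(C)=C/COC(C)=O | intermediate
5 | methyl (2Z,6E)‑8‑acetoxy‑2‑(bromomethyl)‑6‑methylocta‑2,6‑dienoate | COC(=O)/C(CBr)=C/CC/C(C)=C/COC(C)=O | intermediate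
6 | methyl (2E,6E)‑8‑acetoxy‑2‑formyl‑6‑methylocta‑2,6‑dienoate | COC(=O)/C(C=O)=C/CC/C(C)=C/COC(C)=O | intermediate
7 | allyl chloride | C=CCCl | starting material
8 | (+)‑B‑methoxydiisopinocampheylborane, Ipc groups from (−)‑α‑pinene | COB([C@H]1C[C@H]2C[C@@H]([C@@H]1C)C2(C)C)[C@H]1C[C@H]2C[C@@H]([C@@H]1C)C2(C)C | starting material
9 | [(Z)‑3‑chloroallyl]diisopinocampheylborane | Cl/C=C\CB([C@H]1C[C@H]2C[C@@H]([C@@H]1C)C2(C)C)[C@H]1C[C@H]2C[C@@H]([C@@H]1C)C2(C)C | intermediate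
10 | O9 diisopinocampheylborinate of 11 | COC(=O)/C(=C/CC/C(C)=C/COC(C)=O)[C@H](OB([C@H]1C[C@H]2C[C@@H]([C@@H]1C)C2(C)C)[C@H]1C[C@H]2C[C@@H]([C@@H]1C)C2(C)C)[C@@H](Cl)C=C | intermediate
11 | methyl (2E,6E)‑8‑acetoxy‑2‑[(1S,2S)‑2‑chloro‑1‑hydroxybut‑3‑en‑1‑yl]‑6‑methylocta‑2,6‑dienoate | COC(=O)/C(=C/CC/C(C)=C/COC(C)=O)[C@H](O)[C@@H](Cl)C=C | intermediate
12 | methyl (2E,6E)‑2‑[(2S,3R)‑3‑ethenyloxiran‑2‑yl]‑8‑hydroxy‑6‑methylocta‑2,6‑dienoate (cis‑epoxide) | COC(=O)/C(=C/CC/C(C)=C/CO)[C@@H]1O[C@@H]1C=C | intermediate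
13 | methyl (2E,6E)‑2‑[(2S,3R)‑3‑ethenyloxiran‑2‑yl]‑6‑methyl‑8‑oxoocta‑2,6‑dienoate | COC(=O)/C(=C/CC/C(C)=C/C=O)[C@@H]1O[C@@H]1C=C | intermediate
14 | angelic acid, (2Z)‑2‑methylbut‑2‑enoic acid | C/C=C(/C)C(=O)O | starting material
15 | methyl (2E,6E)‑2‑[(1S,2S)‑1‑hydroxy‑2‑{[(2Z)‑2‑methylbut‑2‑enoyl]oxy}but‑3‑en‑1‑yl]‑6‑methyl‑8‑oxoocta‑2,6‑dienoate | COC(=O)/C(=C/CC/C(C)=C/C=O)[C@H](O)[C@@H](OC(=O)/C(C)=C\C)C=C | intermediate
16 | ethyl 2‑[(trimethylsilyl)methyl]prop‑2‑enoate | CCOC(=O)C(=C)C[Si](C)(C)C | starting material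
17 | 2‑[(trimethylsilyl)methyl]prop‑2‑enoic acid | OC(=O)C(=C)C[Si](C)(C)C | intermediate
18 | methyl (2E,6E)‑6‑methyl‑2‑[(1S,2S)‑2‑{[(2Z)‑2‑methylbut‑2‑enoyl]oxy}‑1‑({2‑[(trimethylsilyl)methyl]prop‑2‑enoyl}oxy)but‑3‑en‑1‑yl]‑8‑oxoocta‑2,6‑dienoate | COC(=O)/C(=C/CC/C(C)=C/C=O)[C@H](OC(=O)C(=C)C[Si](C)(C)C)[C@@H](OC(=O)/C(C)=C\C)C=C | intermediate
19 | methyl (2E,6E)‑6‑methyl‑2‑[(2S,3S)‑3‑{[(2Z)‑2‑methylbut‑2‑enoyl]oxy}‑6‑oxo‑5‑[(trimethylsilyl)methyl]‑3,6‑dihydro‑2H‑pyran‑2‑yl]‑8‑oxoocta‑2,6‑dienoate | COC(=O)/C(=C/CC/C(C)=C/C=O)[C@@H]1OC(=O)C(C[Si](C)(C)C)=C[C@@H]1OC(=O)/C(C)=C\C | intermediate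
20 | O6 difluoroboryl derivative of 21 | C=C1C(=O)O[C@H]([C@H]2OC(=O)/C(C)=C\C)/C(C(=O)OC)=C\CC/C(C)=C/[C@@H](OB(F)F)[C@H]12 | intermediate
21 | (6R,7S,8S,9S) bridged isomer of polymatin A: ten‑membered ring closed, 6‑OH free, C12 still lactonised on O9 (9,12‑δ‑lactone), 8‑angelate, C11=C13 methylene | C=C1C(=O)O[C@H]([C@H]2OC(=O)/C(C)=C\C)/C(C(=O)OC)=C\CC/C(C)=C/[C@@H](O)[C@H]12 | intermediate
22 | polymatin A, (6R,7S,8S,9S)‑8‑angeloyloxy‑9‑hydroxy melampolide (ring‑cis C1=C10, ring‑trans C4=C5) 6,12‑olide 14‑methyl ester | C=C1C(=O)O[C@@H]2/C=C(\C)CC/C=C(/C(=O)OC)[C@H](O)[C@@H](OC(=O)/C(C)=C\C)[C@@H]12 | target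

## Step count and weak points

Total steps: 12. Longest linear sequence: 11 (steps 1–8 and 10–12; step 9 is a one‑step side branch).

**Step 12 (ring closure and translactonisation).** The electron‑poor allylsilane may not close the ten‑membered ring, or the open transition state may give the C6 epimer. The fallback sets out from 15 and comes back at 21. It makes the same C6–C7 bond by a closed, six‑membered allylboration, which also avoids any allyl‑metal carbanion that could expel the C8 angelate. Compound 15 is esterified (DCC, DMAP) with purchased 2‑(bromomethyl)acrylic acid (C=C(CBr)C(=O)O) to give the bromomethyl acrylate F1. Ring‑closing metathesis gives the 3‑(bromomethyl)dihydropyranone F2. Borylation with B2pin2 and Pd2(dba)3 (zerovalent palladium, DMSO, rt) gives the allyl pinacol boronate F3. Heating F3 in toluene (80 °C, 2 mM, or Sc(OTf)3 catalysis at 0 °C) transfers the allyl group through a chair transition state (C8 trans to the CH2B group, hence 6,7‑anti) to give the O6 pinacol boronate of the bridged lactone F4. Aqueous work‑up gives 21, which translactonises to 22 as in step 12.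

**Step 8 (epoxide opening).** Attack at C9, SN2′ attack at C1 or the vinyl terminus, or angelate migration would erode the regio‑ and stereochemistry. The fallback sets out from 6 and comes back at 19. It installs O8 as an ether by reagent‑controlled alkoxyallylboration and acylates it only after O9 is locked in the lactone.
- Allyl methoxymethyl ether (C=CCOCOC) is lithiated (sec‑BuLi, THF, −78 °C), trapped with 8 and treated with BF3·OEt2 to give [(Z)‑3‑(methoxymethoxy)allyl]diisopinocampheylborane F5.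
- F5 adds to 6 through the same chair to give the borinate ester F6 and, after 2‑aminoethanol work‑up, the syn (8S,9S) methoxymethyl ether alcohol F7.
- DCC coupling with 17 gives the O9 acrylate F8, and ring‑closing metathesis gives the dihydropyranone F9.
- ZnBr2 and propane‑1‑thiol (CH2Cl2, 0 °C) remove the acetal to give the C8 alcohol F10.
- Yamaguchi esterification with 14 (2,4,6‑trichlorobenzoyl chloride, Et3N, then DMAP) gives the angelate F11.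
- Candida antarctica lipase B (pH 7 buffer) hydrolyses the C6 acetate to give the allylic alcohol F12, and MnO2 oxidises F12 to 19.

**Step 4 (N‑oxide oxidation).** The 2‑formyl enoate is a reactive acceptor, and amines can scramble its geometry towards the isomer with C2 trans to CHO. The fallback sets out from 5 and comes back at 6 without any amine. Ag2O in aqueous acetone hydrolyses the bromide to methyl (2E,6E)‑8‑acetoxy‑2‑(hydroxymethyl)‑6‑methylocta‑2,6‑dienoate F13, and MnO2 (CH2Cl2, rt) oxidises F13 to 6, which is used crude in step 5.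

## Further compounds

F1 | step 12 | methyl (2E,6E)‑2‑[(1S,2S)‑1‑{[2‑(bromomethyl)prop‑2‑enoyl]oxy}‑2‑{[(2Z)‑2‑methylbut‑2‑enoyl]oxy}but‑3‑en‑1‑yl]‑6‑methyl‑8‑oxoocta‑2,6‑dienoate | COC(=O)/C(=C/CC/C(C)=C/C=O)[C@H](OC(=O)C(=C)CBr)[C@@H](OC(=O)/C(C)=C\C)C=C
F2 | step 12 | methyl (2E,6E)‑2‑[(2S,3S)‑5‑(bromomethyl)‑3‑{[(2Z)‑2‑methylbut‑2‑enoyl]oxy}‑6‑oxo‑3,6‑dihydro‑2H‑pyran‑2‑yl]‑6‑methyl‑8‑oxoocta‑2,6‑dienoate | COC(=O)/C(=C/CC/C(C)=C/C=O)[C@@H]1OC(=O)C(CBr)=C[C@@H]1OC(=O)/C(C)=C\C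
F3 | step 12 | methyl (2E,6E)‑6‑methyl‑2‑[(2S,3S)‑3‑{[(2Z)‑2‑methylbut‑2‑enoyl]oxy}‑6‑oxo‑5‑[(4,4,5,5‑tetramethyl‑1,3,2‑dioxaborolan‑2‑yl)methyl]‑3,6‑dihydro‑2H‑pyran‑2‑yl]‑8‑oxoocta‑2,6‑dienoate | COC(=O)/C(=C/CC/C(C)=C/C=O)[C@@H]1OC(=O)C(CB2OC(C)(C)C(C)(C)O2)=C[C@@H]1OC(=O)/C(C)=C\C
F4 | step 12 | O6 pinacol boronate of 21 | C=C1C(=O)O[C@H]([C@H]2OC(=O)/C(C)=C\C)/C(C(=O)OC)=C\CC/C(C)=C/[C@@H](OB3OC(C)(C)C(C)(C)O3)[C@H]12
F5 | step 8 | [(Z)‑3‑(methoxymethoxy)allyl]diisopinocampheylborane | COCO/C=C\CB([C@H]1C[C@H]2C[C@@H]([C@@H]1C)C2(C)C)[C@H]1C[C@H]2C[C@@H]([C@@H]1C)C2(C)C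
F6 | step 8 | O9 diisopinocampheylborinate of F7 | COC(=O)/C(=C/CC/C(C)=C/COC(C)=O)[C@H](OB([C@H]1C[C@H]2C[C@@H]([C@@H]1C)C2(C)C)[C@H]1C[C@H]2C[C@@H]([C@@H]1C)C2(C)C)[C@@H](OCOC)C=C
F7 | step 8 | methyl (2E,6E)‑8‑acetoxy‑2‑[(1S,2S)‑1‑hydroxy‑2‑(methoxymethoxy)but‑3‑en‑1‑yl]‑6‑methylocta‑2,6‑dienoate | COC(=O)/C(=C/CC/C(C)=C/COC(C)=O)[C@H](O)[C@@H](OCOC)C=C
F8 | step 8 | methyl (2E,6E)‑8‑acetoxy‑2‑[(1S,2S)‑2‑(methoxymethoxy)‑1‑({2‑[(trimethylsilyl)methyl]prop‑2‑enoyl}oxy)but‑3‑en‑1‑yl]‑6‑methylocta‑2,6‑dienoate | COC(=O)/C(=C/CC/C(C)=C/COC(C)=O)[C@H](OC(=O)C(=C)C[Si](C)(C)C)[C@@H](OCOC)C=C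
F9 | step 8 | methyl (2E,6E)‑8‑acetoxy‑2‑[(2S,3S)‑3‑(methoxymethoxy)‑6‑oxo‑5‑[(trimethylsilyl)methyl]‑3,6‑dihydro‑2H‑pyran‑2‑yl]‑6‑methylocta‑2,6‑dienoate | COC(=O)/C(=C/CC/C(C)=C/COC(C)=O)[C@@H]1OC(=O)C(C[Si](C)(C)C)=C[C@@H]1OCOC
F10 | step 8 | methyl (2E,6E)‑8‑acetoxy‑2‑[(2S,3S)‑3‑hydroxy‑6‑oxo‑5‑[(trimethylsilyl)methyl]‑3,6‑dihydro‑2H‑pyran‑2‑yl]‑6‑methylocta‑2,6‑dienoate | COC(=O)/C(=C/CC/C(C)=C/COC(C)=O)[C@@H]1OC(=O)C(C[Si](C)(C)C)=C[C@@H]1O
F11 | step 8 | methyl (2E,6E)‑8‑acetoxy‑6‑methyl‑2‑[(2S,3S)‑3‑{[(2Z)‑2‑methylbut‑2‑enoyl]oxy}‑6‑oxo‑5‑[(trimethylsilyl)methyl]‑3,6‑dihydro‑2H‑pyran‑2‑yl]octa‑2,6‑dienoate | COC(=O)/C(=C/CC/C(C)=C/COC(C)=O)[C@@H]1OC(=O)C(C[Si](C)(C)C)=C[C@@H]1OC(=O)/C(C)=C\C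
F12 | step 8 | methyl (2E,6E)‑8‑hydroxy‑6‑methyl‑2‑[(2S,3S)‑3‑{[(2Z)‑2‑methylbut‑2‑enoyl]oxy}‑6‑oxo‑5‑[(trimethylsilyl)methyl]‑3,6‑dihydro‑2H‑pyran‑2‑yl]octa‑2,6‑dienoate | COC(=O)/C(=C/CC/C(C)=C/CO)[C@@H]1OC(=O)C(C[Si](C)(C)C)=C[C@@H]1OC(=O)/C(C)=C\C
F13 | step 4 | methyl (2E,6E)‑8‑acetoxy‑2‑(hydroxymethyl)‑6‑methylocta‑2,6‑dienoate | COC(=O)/C(CO)=C/CC/C(C)=C/COC(C)=O
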